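Whatever happens in this closed flask, the shares of the starting material charged add up to the whole: what is not product is free, bound as intermediate, or in homo dimer. So I follow one share, the part not yet product, and ask how fast it falls.

| setting | north-east | south-east | north-west | south | dawn | spring | dusk | summer | noon |
|---|---|---|---|---|---|---|---|---|---|
| starting material | 0.010 M | 0.010 M | 0.010 M | 0.0070 M | 0.020 M | 0.0060 M | 0.010 M | 0.0050 M | 0.0025 M |
| solid reagent | 0.65 equiv | 1.4 equiv | 2.6 equiv | 1 equiv | 0.670 equiv | 1.50 equiv | 1.00 equiv | 3.00 equiv | 1.00 equiv |
| remark | run made earlier | run made earlier | run made earlier | run made earlier |  |  |  |  |  |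
| time |  |  |  |  | 5.0 h | 5.0 h | 5.0 h | 5.0 h | 5.0 h |

| run | time / h | product / % |
|---|---|---|
| north-east | 0.250 | 0 |
| north-east | 0.500 | 1.6 |
| north-east | 1.00 | 8.4 |
| north-east | 2.00 | 18.3 |
| north-east | 4.00 | 33.4 |
| south-east | 0.250 | 0.2 |
| south-east | 0.500 | 3.1 |
| south-east | 1.00 | 7.0 |
| south-east | 2.00 | 22.3 |
| south-east | 4.00 | 51.5 |
| north-west | 0.667 | 2.9 |
| north-west | 1.33 | 10.4 |
| north-west | 2.00 | 22.2 |
| north-west | 3.00 | 39.0 |
| north-west | 4.00 | 49.8 |
| south | 0.333 | 1.5 |
| south | 0.833 | 3.8 |
| south | 1.50 | 14.3 |
| south | 2.50 | 26.1 |
| south | 4.00 | 41.3 |

(scatter of a reading: 1 percentage point)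

- percentages count the starting material that a species holds: one homo dimer counts as two
- solid, in amounts per volume of the solution: solid reagent
- the numbers in the tables scatter with a standard deviation of 1 percentage point
- steps that have been proposed: 2 starting material -> homo dimer; starting material + partner <-> intermediate; intermediate -> product; solid reagent <-> partner
- at the start none of the solid reagent is in solution

1. ranking by amount of product, in percent of the starting material charged, from high to low, at 5.0 h (dawn / spring / dusk / summer / noon)
2. the amount of product, in percent of the starting material charged of the flask you put first, at 5.0 h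
3. the amount of product, in percent of the starting material charged of the flask you put last, at 5.0 h

North-west holds 0.0260 M of solid per volume, more than the 0.0140 M of south-east, yet at 4.00 h they read 49.8 % and 51.5 %, a gap of 1.7 percentage points against a scatter of 1 point. Summer holds 0.0150 M, more than south-east, so I treat it as a flask with solid to spare and take its rate from north-west. There the share not yet product falls from 77.8 % at 2.00 h to 50.2 % at 4.00 h:

k = ln(ratio of those shares) / elapsed time = 0.219 h⁻¹

This k, a reading with the scatter in it, is the fade constant, the part of what is not yet product that becomes product each hour; I take the fall as pseudo-first-order. Traced back through the 2.00 h reading, my reckoning puts the start of the fall after a lag: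

t₀ = 0.854 h

In this reckoning the product rate starts at k times the whole charge and then falls with the share, each hour multiplying the rate by 0.803. The accumulated slowing up to 5.0 h is:

F = exp(−k(t − t₀)) = 40.3 %

F is also the share not yet product, so I reckon summer at 59.7 % product.

The forecast gives summer > spring > dusk > dawn > noon, with 66 % for summer and 29 % for noon; of summer it says: “excess solid and dilute”. My figure for summer is lower, by 6.3 points.

The flasks give summer > spring > dusk > dawn > noon, with 63.3 % in summer and 26.5 % in noon.

    2 starting material → homo dimer (k = 1.20 M⁻¹ h⁻¹)
    starting material + partner ⇌ intermediate (K = 303 M⁻¹, k = 41.9 M⁻¹ h⁻¹)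
    intermediate → product (k = 0.999 h⁻¹)
    solid reagent ⇌ partner, rate k4*(cs4 - [partner]) while solid is left; crystals form when [partner] > cs4 (solubility = 7.80 mM, k = 4.53 h⁻¹)

In summer at 0.281 h, partner is made 9.69 times as fast as it is used up, each step taken net, and c(partner) reads 0.00763 M at 2.50 h and 0.00772 M at 5.00 h, with 24.3 % of the solid reagent's own charge still solid. Summer's share not yet product is 36.7 % against my F of 40.3 %. For summer read at 20.0 h, the fade constant gives 98.5 % product, and the flask holds 97.2 %, with 2.27 % in homo dimer.

(The earlier runs and the new flask are simulated for substances that don't exist; scatter was added.)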